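**Retrosynthetic overview**
1. The imide ring is made last. C12–C13 comes from an auxiliary-controlled syn aldol between a C12 aldehyde and a 3-cyanopropanoyl imide, and nitrile hydration then closes the succinimide.
2. C17 comes from Wittig methylenation of a C8 ketone. C2–Cl comes from site-selective radical C–H chlorination of the saturated keto ester, in which ring B is deactivated by C8=O, the ester and C6–O.
3. The key disconnection is C9–C10. Ring B arises from a cyclopentanol by a 1,2-shift of C10 from C8 onto the β-carbon of an (E)-γ-oxy enoate (hydrindane to decalin), which gives C8=O and C9–CH2CO2Me at once.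
4. Before that, the same C8 tertiary alcohol directs a β-epoxidation of C5=C6, and radical epoxide opening sets 6β-OH and 5α-H.
5. Ring order: five-membered ring (bought as the dione), ring A (proline annulation, sets C10), ring B (expansion of the five-membered ring), imide ring.

Assumption and convention: the recoverable auxiliary (R)-4-benzyloxazolidin-2-one is treated as a reagent. Labdane numbering is used throughout (β = face of the C20 methyl), and in the hydrindane intermediates the five-membered ring holds C5, C6, C7, C8 and C10 while C9 is still outside the ring.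

**Step 1**
Reactants: 1 2-methylcyclopentane-1,3-dione; 2 but-3-en-2-one (methyl vinyl ketone)
Product: 3 2-methyl-2-(3-oxobutyl)cyclopentane-1,3-dione
Conditions: H2O, AcOH (cat.), 70 °C
Reagents that add atoms: none
Why: Michael addition of the acidic 1,3-dione to the enone in water is clean and forms no stereocentre.

**Step 2**
Reactants: 3 2-methyl-2-(3-oxobutyl)cyclopentane-1,3-dione
Product: 5 (S)-7a-methyl-2,3,7,7a-tetrahydro-1H-indene-1,5(6H)-dione (Hajos–Parrish ketone; C20 methyl β), via cis ketol 4 (not isolated)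
Conditions: (S)-proline (3 mol %), DMF, 16 °C; then H2SO4 (cat.), DMF, 95 °C; recrystallise
Reagents that add atoms: none
Why: In the Hajos–Parrish enamine aldol, (S)-proline distinguishes the two enantiotopic ring carbonyls and sets C10, and acid then dehydrates ketol 4 to the enone.

**Step 3**
Reactants: 5 (S)-Hajos–Parrish ketone
Product: 6 8,8-ethylenedioxy derivative of 5 (saturated C8 ketone masked; enone C3=O/C4=C5 free)
Conditions: TMSOCH2CH2OTMS, TMSOTf (5 mol %), CH2Cl2, −78 to −20 °C
Reagents that add atoms: 1,2-bis(trimethylsilyloxy)ethane C[Si](C)(C)OCCO[Si](C)(C)C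
Why: Noyori ketalisation under kinetic control takes the saturated ketone and leaves the less electrophilic enone and its double-bond position untouched.

**Step 4**
Reactants: 6 C8 ketal of the Hajos–Parrish ketone
Product: 7 8,8-ethylenedioxy-4,4-dimethyl-3-oxo hydrindene with the alkene moved to C5=C6 (10β-methyl)
Conditions: KOtBu (2.6 equiv), MeI (excess), tBuOH, rt
Reagents that add atoms: iodomethane CI
Why: Deconjugative double α-alkylation of the thermodynamic dienolate places both methyl groups on C4 and leaves C5=C6 as the handle for C6 oxygenation.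

**Step 5**
Reactants: 7 4,4-dimethyl-3-oxo ketal
Product: 9 (S)-4,4,7a-trimethyl-2,4,5,6,7,7a-hexahydro-1H-inden-1-one (C8 ketone; C5=C6 alkene), via deoxygenated ketal 8 (not isolated)
Conditions: N2H4·H2O, KOH, diethylene glycol, 130 then 200 °C; extractive work-up; HCl (cat.), THF–H2O, rt
Reagents that add atoms: water O
Why: Wolff–Kishner (Huang-Minlon) reduction removes the neopentyl C3 carbonyl while ketal and hindered alkene survive base, and mild ketal hydrolysis gives the β,γ-unsaturated cyclopentanone, the more stable isomer as in 14-en-17-one steroids.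

**Step 6**
Reactants: 9 (S)-4,4,7a-trimethylhexahydroinden-1-one; 10 methyl propiolate
Product: 12 tertiary propargylic alcohol (8β-OH cis to C20; 8α-C≡C–CO2Me; C5=C6 alkene), via lithium acetylide 11 (not isolated)
Conditions: 10, LiN(iPr)2, THF, −78 °C; then 9, −78 °C; AcOH quench
Reagents that add atoms: lithium diisopropylamide [Li+].CC(C)[N-]C(C)C (its Li stands only in 11)
Why: 1,2-addition of a weakly basic acetylide occurs on the α face opposite the angular methyl, as with 17-keto steroids, and this sets the 8β-OH.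

**Step 7**
Reactants: 12 tertiary propargylic alcohol
Product: 13 (E)-γ-hydroxy enoate (8β-OH; 8α-(E)-CH=CH–CO2Me; C5=C6 alkene)
Conditions: NaAlH2(OCH2CH2OMe)2 (2 equiv), THF, −72 °C; aq. work-up
Reagents that add atoms: none
Why: Alkoxide-directed trans-hydroalumination of the γ-hydroxy ynoate followed by protonolysis gives only the (E)-enoate, which cannot lactonise.

**Step 8**
Reactants: 13 (E)-γ-hydroxy enoate
Product: 14 5β,6β-epoxide of 13
Conditions: VO(acac)2 (5 mol %), tBuOOH (decane), CH2Cl2, 0 °C to rt
Reagents that add atoms: tert-butyl hydroperoxide CC(C)(C)OO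
Why: In this hydroxyl-directed vanadium-catalysed epoxidation of a cyclopent-3-enol, the peroxide bound to the 8β-OH is delivered to the same face and sets C6–O β, while the electron-poor enoate stays inert.

**Step 9**
Reactants: 14 5β,6β-epoxide
Product: 15 trans-hydrindane 6β,8β-diol (5α-H; 8α-(E)-CH=CH–CO2Me)
Conditions: Cp2TiCl2 (20 mol %), Mn, 2,4,6-collidine·HCl, 1,4-cyclohexadiene, THF, rt
Reagents that add atoms: none
Why: Reductive radical epoxide opening by Cp2TiCl (trivalent titanium) cleaves C5–O to the tertiary radical, keeps the C6–O β bond, avoids cationic methyl shifts, and takes H from cyclohexadiene on the open α face (the β face carries C19, C20 and the titanium alkoxide), which sets 5α-H.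

**Step 10**
Reactants: 15 trans-hydrindane 6β,8β-diol
Product: 18 methyl 6β-(trimethylsilyloxy)-8-oxo-13,14,15,16,17-pentanorlabdan-12-oate (trans-decalin; 5α-H; 9α-H; 10β-Me), via bis-TMS ether 16 (not isolated), via silyl ketene acetal 17 (not isolated)
Conditions: TMSOTf (2.5 equiv), 2,6-lutidine (2.2 equiv), CH2Cl2 (0.02 M), −78 to 0 °C; TMSNTf2 (10 mol %), 0 °C to rt; aq. NaHCO3; DBU (0.1 equiv), CH2Cl2, rt
Reagents that add atoms: trimethylsilyl triflate C[Si](C)(C)OS(=O)(=O)C(F)(F)F
Why: Proposed new method: a silylium-catalysed vinylogous semipinacol ring expansion of an unstrained cyclopentanol, in which O-silylation of the ester makes C9 strongly electrophilic while the enoate blocks ionisation at C8, so the C8–C10 σ bond (pushed by the C8 silyloxy oxygen) migrates to C9 with retention at C10 to give C8=O and ketene acetal 17, with the silyl group passing on as chain carrier; C10 migrates rather than C7 because it is fully substituted and C7 is deactivated by the neighbouring C6–OTMS; C=O formation and release of trans-hydrindane strain and C8/C10 crowding drive the shift; C9 is α to the new ketone and is equilibrated by DBU to the equatorial β side chain; the closest known reaction type is the vinylogous α-ketol (semipinacol-type) rearrangement, shown so far only for strained cyclobutanols under iminium activation.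

**Step 11**
Reactants: 18 6β-silyloxy 8-oxo ester
Product: 19 methyl 2α-chloro-6β-(trimethylsilyloxy)-8-oxo-13,14,15,16,17-pentanorlabdan-12-oate
Conditions: N-tert-butyl-N-chloro-3,5-bis(trifluoromethyl)benzamide (1.1 equiv), Cs2CO3, PhH, 55 °C, white LEDs
Reagents that add atoms: N-tert-butyl-N-chloro-3,5-bis(trifluoromethyl)benzamide CC(C)(C)N(Cl)C(=O)c1cc(C(F)(F)F)cc(C(F)(F)F)c1
Why: In this amidyl-radical C–H chlorination (radical chain), the bulky electrophilic radical abstracts from the most accessible and most electron-rich methylene, C2, as it does in sclareolide, and chlorine transfer on the α face opposite the axial C19 and C20 methyls gives the equatorial 2α-chloride.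

**Step 12**
Reactants: 19 2α-chloro 8-oxo ester
Product: 20 methyl 2α-chloro-6β-(trimethylsilyloxy)-13,14,15,16-tetranorlabd-8(17)-en-12-oate
Conditions: Ph3PCH3Br (3 equiv), KOtBu (2.8 equiv), THF, 0 °C to rt
Reagents that add atoms: methyltriphenylphosphonium bromide C[P+](c1ccccc1)(c1ccccc1)c1ccccc1.[Br-]
Why: Wittig methylenation installs C17 on the only ketone; the ester, the equatorial chloride and the poor silyloxy leaving group are tolerated, and C9 already holds its thermodynamic configuration.

**Step 13**
Reactants: 20 exocyclic alkene ester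
Product: 21 2α-chloro-6β-(trimethylsilyloxy)-13,14,15,16-tetranorlabd-8(17)-en-12-al
Conditions: iBu2AlH (1.1 equiv), CH2Cl2, −78 °C; aq. work-up
Reagents that add atoms: none
Why: Partial ester reduction stops at the aluminium hemiacetal at −78 °C, which collapses to the aldehyde on work-up without touching C–Cl, the alkene or the silyl ether.

**Step 14**
Reactants: 22 3-cyanopropanoic acid
Product: 24 (R)-4-benzyl-3-(3-cyanopropanoyl)oxazolidin-2-one, via mixed pivalic anhydride 23 (not isolated)
Conditions: PivCl, Et3N, THF, −20 °C; then (R)-4-benzyloxazolidin-2-one, LiCl, rt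
Reagents that add atoms: (R)-4-benzyloxazolidin-2-one O=C1N[C@H](Cc2ccccc2)CO1; pivaloyl chloride CC(C)(C)C(=O)Cl (stands only in 23)
Why: Mixed-anhydride N-acylation of the oxazolidinone assisted by LiCl is routine, and the only stereocentre is that of the auxiliary.

**Step 15**
Reactants: 24 (R)-4-benzyl-3-(3-cyanopropanoyl)oxazolidin-2-one; 21 C12 aldehyde
Product: 26 syn aldol adduct (12S,13R; 12-OH; C13 bears CH2CN and the acyl oxazolidinone), via Z boron enolate 25 (not isolated)
Conditions: 24, Bu2BOTf (1.1 equiv), Et3N (1.3 equiv), CH2Cl2, −78 to 0 °C; 21, −78 to 0 °C; MeOH, pH 7 buffer (NaH2PO4/Na2HPO4), 30 % H2O2, 0 °C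
Reagents that add atoms: dibutylboron triflate CCCCB(CCCC)OS(=O)(=O)C(F)(F)F (its Bu2B stands only in 25)
Why: In the Evans syn aldol, the Z boron enolate reacts through a closed chair transition state whose face is fixed by the (R)-auxiliary, which sets 12S and 13R together and overrides the remote C9 centre.

**Step 16**
Reactants: 26 syn aldol adduct
Product: 29 haterumaimide F, via primary amide 27 (not isolated), via TMS-protected imide 28 (not isolated)
Conditions: [PtH(PMe2OH)(PMe2O)2H] (2 mol %), EtOH–H2O 4:1, 70 °C; DBU (0.2 equiv), rt; 1 M HCl, THF, rt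
Reagents that add atoms: water O
Why: Neutral platinum-catalysed nitrile hydration gives the primary amide, which closes the five-membered imide by intramolecular N-acylation with loss of the auxiliary; the imide N–H buffers the base so C13 is not epimerised, and dilute acid removes the TMS ether.

**Compound list**
1 | 2-methylcyclopentane-1,3-dione | CC1C(=O)CCC1=O | starting material
2 | but-3-en-2-one | C=CC(C)=O | starting material
3 | 2-methyl-2-(3-oxobutyl)cyclopentane-1,3-dione | CC(=O)CCC1(C)C(=O)CCC1=O | intermediate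
4 | (3aS,7aS)-3a-hydroxy-7a-methylhexahydro-1H-indene-1,5(4H)-dione | C[C@]12CCC(=O)C[C@@]1(O)CCC2=O | intermediate
5 | (S)-7a-methyl-2,3,7,7a-tetrahydro-1H-indene-1,5(6H)-dione | C[C@]12CCC(=O)C=C1CCC2=O | intermediate
6 | C8 ethylene ketal of 5 | C[C@]12CCC(=O)C=C1CCC23OCCO3 | intermediate
7 | 8,8-ethylenedioxy-4,4-dimethyl-3-oxo hydrindene, C5=C6 | C[C@]12CCC(=O)C(C)(C)C1=CCC23OCCO3 | intermediate
8 | 8,8-ethylenedioxy-4,4,10β-trimethyl hydrindene, C5=C6 | C[C@]12CCCC(C)(C)C1=CCC23OCCO3 | intermediate
9 | (S)-4,4,7a-trimethyl-2,4,5,6,7,7a-hexahydro-1H-inden-1-one | C[C@]12CCCC(C)(C)C1=CCC2=O | intermediate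
10 | methyl propiolate | C#CC(=O)OC | starting material
11 | methyl 3-lithiopropiolate | [Li]C#CC(=O)OC | intermediate
12 | 8β-hydroxy-8α-(methoxycarbonylethynyl) hydrindene, C5=C6 | O[C@@]1(C#CC(=O)OC)CC=C2C(C)(C)CCC[C@]12C | intermediate
13 | (E)-γ-hydroxy enoate, 8β-OH, C5=C6 | O[C@@]1(/C=C/C(=O)OC)CC=C2C(C)(C)CCC[C@]12C | intermediate
14 | 5β,6β-epoxide of 13 | O[C@@]1(/C=C/C(=O)OC)C[C@H]2O[C@]23C(C)(C)CCC[C@]13C | intermediate
15 | trans-hydrindane 6β,8β-diol, 5α-H, (E)-enoate at C8α | O[C@@]1(/C=C/C(=O)OC)C[C@@H](O)[C@H]2C(C)(C)CCC[C@]12C | intermediate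
16 | 6,8-bis(trimethylsilyl) ether of 15 | C[Si](C)(C)O[C@@]1(/C=C/C(=O)OC)C[C@@H](O[Si](C)(C)C)[C@H]2C(C)(C)CCC[C@]12C | intermediate
17 | ring-expanded 8-oxo decalin, C11=C12 silyl ketene acetal (C9 drawn as after equilibration) | O=C1C[C@@H](O[Si](C)(C)C)[C@H]2C(C)(C)CCC[C@]2(C)[C@H]1C=C(OC)O[Si](C)(C)C | intermediate
18 | methyl 6β-(trimethylsilyloxy)-8-oxo-13,14,15,16,17-pentanorlabdan-12-oate | O=C1C[C@@H](O[Si](C)(C)C)[C@H]2C(C)(C)CCC[C@]2(C)[C@H]1CC(=O)OC | intermediate
19 | methyl 2α-chloro-6β-(trimethylsilyloxy)-8-oxo-13,14,15,16,17-pentanorlabdan-12-oate | O=C1C[C@@H](O[Si](C)(C)C)[C@H]2C(C)(C)C[C@H](Cl)C[C@]2(C)[C@H]1CC(=O)OC | intermediate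
20 | methyl 2α-chloro-6β-(trimethylsilyloxy)-13,14,15,16-tetranorlabd-8(17)-en-12-oate | C=C1C[C@@H](O[Si](C)(C)C)[C@H]2C(C)(C)C[C@H](Cl)C[C@]2(C)[C@H]1CC(=O)OC | intermediate
21 | 2α-chloro-6β-(trimethylsilyloxy)-13,14,15,16-tetranorlabd-8(17)-en-12-al | C=C1C[C@@H](O[Si](C)(C)C)[C@H]2C(C)(C)C[C@H](Cl)C[C@]2(C)[C@H]1CC=O | intermediate
22 | 3-cyanopropanoic acid | N#CCCC(=O)O | starting material
23 | 3-cyanopropanoic pivalic anhydride | N#CCCC(=O)OC(=O)C(C)(C)C | intermediate
24 | (R)-4-benzyl-3-(3-cyanopropanoyl)oxazolidin-2-one | N#CCCC(=O)N1[C@H](Cc2ccccc2)COC1=O | intermediate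
25 | (Z)-dibutylboron enolate of 24 | CCCCB(CCCC)O/C(=C\CC#N)N1[C@H](Cc2ccccc2)COC1=O | intermediate
26 | syn aldol adduct (12S,13R) | C=C1C[C@@H](O[Si](C)(C)C)[C@H]2C(C)(C)C[C@H](Cl)C[C@]2(C)[C@H]1C[C@H](O)[C@@H](CC#N)C(=O)N1[C@H](Cc2ccccc2)COC1=O | intermediate
27 | primary amide from 26 | C=C1C[C@@H](O[Si](C)(C)C)[C@H]2C(C)(C)C[C@H](Cl)C[C@]2(C)[C@H]1C[C@H](O)[C@@H](CC(N)=O)C(=O)N1[C@H](Cc2ccccc2)COC1=O | intermediate
28 | 6-O-trimethylsilyl haterumaimide F | C=C1C[C@@H](O[Si](C)(C)C)[C@H]2C(C)(C)C[C@H](Cl)C[C@]2(C)[C@H]1C[C@H](O)[C@H]1CC(=O)NC1=O | intermediate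
29 | haterumaimide F | C=C1C[C@@H](O)[C@H]2C(C)(C)C[C@H](Cl)C[C@]2(C)[C@H]1C[C@H](O)[C@H]1CC(=O)NC1=O | target

**Totals**
Total step count: 16. Longest linear sequence: 15 (steps 1 to 13, then 15 and 16).

**Steps most likely to fail**

**The new ring expansion (step 10).**
- Risks: the shift may be too slow without ring strain, 17 may add to activated 16, or E to Z isomerisation may end in a butenolide.
- The fallback uses known chemistry, sets out from 16 (made from 15 with TMSOTf and 2,6-lutidine and isolated this time) and returns at 18.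
- Ozonolysis (O3, CH2Cl2, −78 °C; Me2S) cuts the enoate to the 8α-formyl bis-silyl ether F1.
- LiCH2CO2Me (from methyl acetate and LiN(iPr)2, THF, −78 °C) adds to give the β-hydroxy ester F2 as C9 epimers.
- MsCl in pyridine gives the C9 mesylate F3.
- Et2AlCl (CH2Cl2, −78 to 0 °C) then triggers the classical semipinacol ring expansion of a 2-oxy mesylate. C10 migrates anti to the leaving group, and brief DBU treatment converges both C9 epimers on 18.

**The C2-selective C–H chlorination (step 11).**
- Risks: abstraction of the C6 carbinol hydrogen, or C1/C3 chlorides.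
- The fallback replaces direct halogenation by an oxidation, reduction and substitution sequence. It sets out from 18 and returns at 19.
- [Fe((S,S)-PDP)(MeCN)2](SbF6)2 with H2O2 and AcOH in MeCN oxidises the same methylene to the 2,8-dione F4.
- LiBH(sBu)3 (1 equiv, THF, −78 °C) reduces the less hindered C2 ketone from the α face to the axial 2β-alcohol F5.
- PPh3 and CCl4 (Appel reaction, inversion from the open α face) give the equatorial chloride 19.

**The directed β-epoxidation (step 8).**
- Risk: the β face of C5=C6 is flanked by C19 and C20.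
- The fallback drops the epoxide altogether. It sets out from 13 and returns at 15, bypassing step 9 as well.
- NBS in aqueous acetone with HClO4 (cat.) forms the bromonium ion on the open α face. Water opens it anti at C6, because C5 is shielded on both sides, to give the 5α-bromo-6β,8β-diol F6.
- Bu3SnH with AIBN (PhH, 80 °C) removes bromine through the same C5 radical, which takes hydrogen on the α face to give 15.

**Further compounds**
F1 | step 10 | 8α-formyl-6β,8β-bis(trimethylsilyloxy) trans-hydrindane | C[Si](C)(C)O[C@@]1(C=O)C[C@@H](O[Si](C)(C)C)[C@H]2C(C)(C)CCC[C@]12C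
F2 | step 10 | methyl 3-hydroxy-3-[6β,8β-bis(trimethylsilyloxy)hydrindan-8α-yl]propanoate (C9 epimers) | C[Si](C)(C)O[C@@]1(C(O)CC(=O)OC)C[C@@H](O[Si](C)(C)C)[C@H]2C(C)(C)CCC[C@]12C
F3 | step 10 | C9 mesylate of F2 | C[Si](C)(C)O[C@@]1(C(CC(=O)OC)OS(C)(=O)=O)C[C@@H](O[Si](C)(C)C)[C@H]2C(C)(C)CCC[C@]12C
F4 | step 11 | methyl 6β-(trimethylsilyloxy)-2,8-dioxo-13,14,15,16,17-pentanorlabdan-12-oate | O=C1C[C@@H](O[Si](C)(C)C)[C@H]2C(C)(C)CC(=O)C[C@]2(C)[C@H]1CC(=O)OC
F5 | step 11 | methyl 2β-hydroxy-6β-(trimethylsilyloxy)-8-oxo-13,14,15,16,17-pentanorlabdan-12-oate | O=C1C[C@@H](O[Si](C)(C)C)[C@H]2C(C)(C)C[C@@H](O)C[C@]2(C)[C@H]1CC(=O)OC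
F6 | step 8 | 5α-bromo-6β,8β-dihydroxy hydrindane with the (E)-enoate at C8α | O[C@@]1(/C=C/C(=O)OC)C[C@@H](O)[C@@]2(Br)C(C)(C)CCC[C@]12C
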